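**Retrosynthetic overview**

1. Locants follow germacrane numbering (ring C1–C10, lactone carbons C11/C12/C13, lactone oxygen on C6, angelate on O8). The ten-membered ring is opened at the Z C1=C10 alkene, by ring-closing metathesis of a diol that carries a C1 vinyl and a C10 isopropenyl group.
2. The α-methylene-γ-lactone is disconnected at O–C6 and C11–C7 in one (3+2) event: a palladium-catalysed carbo-oxygenation of a (4E,6Z)-diene by 2-bromoacrylic acid, which is tethered to O8 as a diisopropylsilyl ester.
3. The feature that allows this: the lactone oxygen sits on C6, allylic to the C4=C5 alkene, with C11 on the adjacent C7 and an oxygen on C8. C7–C6–C5=C4 is therefore the footprint of a C4=C5–C6=C7 diene after 1,2-addition through an allylpalladium, and O8 is the handle for the tether.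
4. The dienol comes from an enyne by cis semireduction. C8 and C9 are set together by an asymmetric γ-alkoxyallylboration of an ynal, made by Sonogashira coupling of an E vinyl iodide that carries C2 from (S)-2-vinyloxirane.
5. Ring order: γ-lactone first (step 10), ten-membered carbocycle second (step 13). C2 is bought, C8/C9 are set by the reagent, and C7 and C6 are relayed from C8 in the key step.

Key step: step 10

Assumption: (S)-2-vinyloxirane is taken as a commercial, enantiopure starting material, and angelic acid supplies the Z geometry of the ester. Locants C1–C13 in the text are those of the target.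

**Step 1**
Reactants: 1 (S)-2-vinyloxirane; 2 lithium acetylide–ethylenediamine complex
Product: 3 (R)-hex-1-en-5-yn-3-ol
Conditions: DMSO, 0 °C to rt; then H2O
Reagents that add atoms: none
Why: Epoxide alkynylation by SN2 attack of the acetylide at the unsubstituted ring carbon leaves the C2 stereocentre untouched, so the bought (S)-epoxide should give the (R)-alcohol (the descriptor changes only through the priority rules).

**Step 2**
Reactants: 3 (R)-hex-1-en-5-yn-3-ol
Product: 5 (3R,5E)-6-iodo-5-methylhexa-1,5-dien-3-ol, via alkenylalane 4 (not isolated)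
Conditions: AlMe3 (3 equiv), Cp2ZrCl2 (0.25 equiv), CH2Cl2, 0 °C to rt; then I2, THF, −30 to 0 °C; aq. KNaC4H4O6 (potassium sodium tartrate)
Reagents that add atoms: trimethylaluminium (C[Al](C)C); iodine (II)
Why: Negishi zirconium-catalysed carboalumination adds methyl and aluminium syn across the terminal alkyne with aluminium on the terminal carbon, and iodinolysis with retention should give the E vinyl iodide that becomes the C4=C5 alkene.

**Step 3**
Reactants: 5 (3R,5E)-6-iodo-5-methylhexa-1,5-dien-3-ol
Product: 6 (1E,4R)-1-iodo-4-(methoxymethoxy)-2-methylhexa-1,5-diene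
Conditions: MOMCl, iPr2NEt, CH2Cl2, 0 °C to rt
Reagents that add atoms: chloromethyl methyl ether (COCCl)
Why: Methoxymethyl ether formation by O-alkylation protects O2 until step 12 and does not touch the stereocentre.

**Step 4**
Reactants: 6 (1E,4R)-1-iodo-4-(methoxymethoxy)-2-methylhexa-1,5-diene; 7 prop-2-yn-1-ol
Product: 8 (4E,7R)-7-(methoxymethoxy)-5-methylnona-4,8-dien-2-yn-1-ol
Conditions: Pd(PPh3)2Cl2 (3 mol %), CuI (6 mol %), Et3N, THF, rt
Reagents that add atoms: none
Why: Sonogashira coupling of a vinyl iodide with a terminal alkyne proceeds with retention of the E alkene geometry and tolerates the acetal and the terminal alkene.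

**Step 5**
Reactants: 8 (4E,7R)-7-(methoxymethoxy)-5-methylnona-4,8-dien-2-yn-1-ol
Product: 9 (4E,7R)-7-(methoxymethoxy)-5-methylnona-4,8-dien-2-ynal
Conditions: activated MnO2, CH2Cl2, rt
Reagents that add atoms: none
Why: MnO2 oxidation is selective for the propargylic alcohol and should give the ynal without over-oxidation, to be used directly.

**Step 6**
Reactants: 10 2-methylprop-2-en-1-ol
Product: 11 3-(methoxymethoxy)-2-methylprop-1-ene
Conditions: MOMCl, iPr2NEt, CH2Cl2, 0 °C to rt
Reagents that add atoms: chloromethyl methyl ether (COCCl)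
Why: Methoxymethyl ether formation gives the allyl ether needed for the alkoxyallylboration and fixes the protecting group that O9 will carry.

**Step 7**
Reactants: 11 3-(methoxymethoxy)-2-methylprop-1-ene; 9 (4E,7R)-7-(methoxymethoxy)-5-methylnona-4,8-dien-2-ynal
Product: 14 (3R,4R,7E,10R)-3,10-bis(methoxymethoxy)-2,8-dimethyldodeca-1,7,11-trien-5-yn-4-ol, via allylborane 12 (not isolated), via borinate ester 13 (not isolated)
Conditions: 11, sec-BuLi, THF, −78 °C; (−)-B-methoxydiisopinocampheylborane; BF3·OEt2; then 9, −78 °C; then NaOH, H2O2, 0 °C to rt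
Reagents that add atoms: none
Why: Brown asymmetric γ-alkoxyallylboration: lithiation next to oxygen gives the chelated Z oxyallyl anion, and its Z diisopinocampheylborane adds through a chair (Zimmerman–Traxler) transition state, so the Z geometry sets the 8,9-syn relation and the isopinocampheyl groups from (+)-α-pinene direct attack to the Si face of the aldehyde, which sets C8 (R) and C9 (R) and leaves O8 free and O9 protected.

**Step 8**
Reactants: 14 (3R,4R,7E,10R)-3,10-bis(methoxymethoxy)-2,8-dimethyldodeca-1,7,11-trien-5-yn-4-ol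
Product: 15 (3R,4R,5Z,7E,10R)-3,10-bis(methoxymethoxy)-2,8-dimethyldodeca-1,5,7,11-tetraen-4-ol
Conditions: Zn dust activated with Cu(OAc)2 and AgNO3, MeOH/H2O (1:1), 45 °C
Reagents that add atoms: none
Why: Activated zinc reduces a conjugated enyne by cis semireduction and leaves isolated alkenes alone, so the (4E,6Z)-diene should form without over-reduction of the vinyl and isopropenyl groups.

**Step 9**
Reactants: 15 (3R,4R,5Z,7E,10R)-3,10-bis(methoxymethoxy)-2,8-dimethyldodeca-1,5,7,11-tetraen-4-ol; 16 2-bromoprop-2-enoic acid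
Product: 18 {[(3R,4R,5Z,7E,10R)-3,10-bis(methoxymethoxy)-2,8-dimethyldodeca-1,5,7,11-tetraen-4-yl]oxy}di(propan-2-yl)silyl 2-bromoprop-2-enoate, via chlorosilyl ether 17 (not isolated)
Conditions: iPr2SiCl2 (3 equiv), iPr2NEt, DMAP (cat.), CH2Cl2, 0 °C; excess silane removed in vacuo; then 16, iPr2NEt, CH2Cl2, 0 °C; filtered under argon and used crude
Reagents that add atoms: dichlorodi(propan-2-yl)silane (CC(C)[Si](Cl)(Cl)C(C)C)
Why: Stepwise substitution at silicon (silyl ether, then silyl ester formation) should place the monochlorosilyl group on the only free hydroxyl (O8) and let the carboxylate displace the second chloride, with no stereocentre touched.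

**Step 10**
Reactants: 18 {[(3R,4R,5Z,7E,10R)-3,10-bis(methoxymethoxy)-2,8-dimethyldodeca-1,5,7,11-tetraen-4-yl]oxy}di(propan-2-yl)silyl 2-bromoprop-2-enoate
Product: 20 (4R,5R)-4-[(1R,2R)-1-hydroxy-2-(methoxymethoxy)-3-methylbut-3-en-1-yl]-5-[(1E,4R)-4-(methoxymethoxy)-2-methylhexa-1,5-dien-1-yl]-3-methylideneoxolan-2-one, via bromosilyl ether lactone 19 (not isolated)
Conditions: Pd2(dba)3 (5 mol %), tri(2-furyl)phosphine (20 mol %), n-Bu4NBr (1 equiv), MeCN, 60 °C; then HF·pyridine, pyridine, THF, 0 °C
Reagents that add atoms: none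
Why: Proposed new method: zerovalent palladium should insert into the C–Br bond of the 2-bromoacrylate, and the silyl ester tether then holds the vinylpalladium over C7, so that a 7-exo-trig syn-carbopalladation forms C11–C7 and leaves an η3-allylpalladium over C6–C5–C4 that the ester carbonyl oxygen attacks at C6 in a 5-exo closure while bromide takes the silyl group, which gives lactone 19 and returns zerovalent palladium; the closest known reaction type is the Larock heteroannulation of 1,3-dienes with vinyl or aryl halides that carry a carboxylic acid, made intramolecular here by a temporary silicon tether. The transient seven-membered silyl ester ring closes by 7-exo-trig insertion and the γ-lactone by 5-exo attack of oxygen on the allyl terminus anti to palladium. C7 is controlled by C8: 1,3-allylic strain in the 6Z alkene holds H8 in the diene plane, and the tether can deliver C11 only to the face on which O8 lies, which is the 7,8-syn relation of the target. C6 is controlled by the alkene geometry, since syn addition of C11 and palladium across the Z alkene followed by anti C–O formation is a net anti addition and gives the trans-disubstituted lactone; bromide in excess and the silyl mask keep the carboxyl oxygen off palladium, which closes the syn pathway. The step needs regioselectivity (C11 to the diene terminus C7, oxygen to C6 and not to tertiary C4), secured by ring size (seven and five against eight and seven), retention of the 4E geometry, secured by the s-trans diene that gives the syn,syn-allyl, and chemoselectivity over the C1 vinyl and C10 isopropenyl groups, which the tethered vinylpalladium cannot reach in a small ring. HF·pyridine in the work-up then cleaves the bromosilyl ether 19 to free O8–H.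

**Step 11**
Reactants: 20 (4R,5R)-4-[(1R,2R)-1-hydroxy-2-(methoxymethoxy)-3-methylbut-3-en-1-yl]-5-[(1E,4R)-4-(methoxymethoxy)-2-methylhexa-1,5-dien-1-yl]-3-methylideneoxolan-2-one; 21 (2Z)-2-methylbut-2-enoic acid (angelic acid)
Product: 23 (1R,2R)-2-(methoxymethoxy)-1-{(2R,3S)-2-[(1E,4R)-4-(methoxymethoxy)-2-methylhexa-1,5-dien-1-yl]-4-methylidene-5-oxooxolan-3-yl}-3-methylbut-3-en-1-yl (2Z)-2-methylbut-2-enoate, via mixed anhydride 22 (not isolated)
Conditions: 21, 2,4,6-trichlorobenzoyl chloride, Et3N, toluene, rt; then 20, toluene, 75 °C (no DMAP)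
Reagents that add atoms: none
Why: Yamaguchi-type esterification through the mixed anhydride acylates the only free hydroxyl (O8), and leaving out a nucleophilic catalyst and strong base should avoid Z-to-E isomerisation of the angelate and translactonisation onto O8.

**Step 12**
Reactants: 23 (1R,2R)-2-(methoxymethoxy)-1-{(2R,3S)-2-[(1E,4R)-4-(methoxymethoxy)-2-methylhexa-1,5-dien-1-yl]-4-methylidene-5-oxooxolan-3-yl}-3-methylbut-3-en-1-yl (2Z)-2-methylbut-2-enoate
Product: 25 (1R,2R)-2-hydroxy-1-{(2R,3S)-2-[(1E,4R)-4-hydroxy-2-methylhexa-1,5-dien-1-yl]-4-methylidene-5-oxooxolan-3-yl}-3-methylbut-3-en-1-yl (2Z)-2-methylbut-2-enoate, via bis(bromomethyl) ether 24 (not isolated)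
Conditions: Me2BBr (4 equiv), CH2Cl2, −78 °C; then THF/sat. aq. NaHCO3, 0 °C
Reagents that add atoms: none
Why: Acetal cleavage with Me2BBr opens each methoxymethyl acetal at −78 °C to a bromomethyl ether that hydrolyses on bicarbonate work-up, which esters, the lactone and the alkenes should survive, and it is done before ring closure so that the acid-sensitive cyclodecadiene never meets a Lewis acid.

**Step 13**
Reactants: 25 (1R,2R)-2-hydroxy-1-{(2R,3S)-2-[(1E,4R)-4-hydroxy-2-methylhexa-1,5-dien-1-yl]-4-methylidene-5-oxooxolan-3-yl}-3-methylbut-3-en-1-yl (2Z)-2-methylbut-2-enoate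
Product: 26 (3aS,4R,5R,6Z,8R,10E,11aR)-5,8-dihydroxy-6,10-dimethyl-3-methylidene-2-oxo-2,3,3a,4,5,8,9,11a-octahydrocyclodeca[b]furan-4-yl (2Z)-2-methylbut-2-enoate (target)
Conditions: second-generation Grubbs catalyst (10 mol %), 1,4-benzoquinone (20 mol %), toluene (1 mM), 80 °C, argon sparge
Reagents that add atoms: none
Why: Ring-closing metathesis should start at the C1 vinyl group and close onto the C10 isopropenyl group, helped by the two allylic hydroxyls, and a ten-membered ring that already holds the E C4=C5 alkene and the trans-fused lactone should form the new trisubstituted alkene as the less strained Z isomer.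

**Compound list**

1 | (S)-2-vinyloxirane | C=C[C@H]1CO1 | starting material
2 | lithium acetylide–ethylenediamine complex | [Li]C#C.NCCN | starting material
3 | (R)-hex-1-en-5-yn-3-ol | C=C[C@H](O)CC#C | intermediate
4 | (E)-alkenylalane, O-dimethylaluminium alkoxide of the carboalumination product | C=C[C@H](O[Al](C)C)C/C(C)=C/[Al](C)C | intermediate (not isolated)
5 | (3R,5E)-6-iodo-5-methylhexa-1,5-dien-3-ol | C=C[C@H](O)C/C(C)=C/I | intermediate
6 | (1E,4R)-1-iodo-4-(methoxymethoxy)-2-methylhexa-1,5-diene | C=C[C@H](OCOC)C/C(C)=C/I | intermediate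
7 | prop-2-yn-1-ol | C#CCO | starting material
8 | (4E,7R)-7-(methoxymethoxy)-5-methylnona-4,8-dien-2-yn-1-ol | OCC#C/C=C(C)/C[C@@H](OCOC)C=C | intermediate
9 | (4E,7R)-7-(methoxymethoxy)-5-methylnona-4,8-dien-2-ynal | O=CC#C/C=C(C)/C[C@@H](OCOC)C=C | intermediate
10 | 2-methylprop-2-en-1-ol | C=C(C)CO | starting material
11 | 3-(methoxymethoxy)-2-methylprop-1-ene | C=C(C)COCOC | intermediate
12 | [(Z)-3-(methoxymethoxy)-2-methylallyl]diisopinocampheylborane (isopinocampheyl groups from (+)-α-pinene) | COCO/C=C(C)\CB([C@@H]1C[C@@H]2C[C@H]([C@H]1C)C2(C)C)[C@@H]1C[C@@H]2C[C@H]([C@H]1C)C2(C)C | intermediate (not isolated)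
13 | diisopinocampheylborinate ester of 14 at O8 | C=C(C)[C@@H](OCOC)[C@H](OB([C@@H]1C[C@@H]2C[C@H]([C@H]1C)C2(C)C)[C@@H]1C[C@@H]2C[C@H]([C@H]1C)C2(C)C)C#C/C=C(C)/C[C@@H](OCOC)C=C | intermediate (not isolated)
14 | (3R,4R,7E,10R)-3,10-bis(methoxymethoxy)-2,8-dimethyldodeca-1,7,11-trien-5-yn-4-ol | C=C(C)[C@@H](OCOC)[C@H](O)C#C/C=C(C)/C[C@@H](OCOC)C=C | intermediate
15 | (3R,4R,5Z,7E,10R)-3,10-bis(methoxymethoxy)-2,8-dimethyldodeca-1,5,7,11-tetraen-4-ol | C=C(C)[C@@H](OCOC)[C@H](O)/C=C\C=C(C)\C[C@@H](OCOC)C=C | intermediate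
16 | 2-bromoprop-2-enoic acid | C=C(Br)C(=O)O | starting material
17 | chlorodi(propan-2-yl)silyl ether of 15 at O8 | C=C(C)[C@@H](OCOC)[C@H](O[Si](Cl)(C(C)C)C(C)C)/C=C\C=C(C)\C[C@@H](OCOC)C=C | intermediate (not isolated)
18 | {[(3R,4R,5Z,7E,10R)-3,10-bis(methoxymethoxy)-2,8-dimethyldodeca-1,5,7,11-tetraen-4-yl]oxy}di(propan-2-yl)silyl 2-bromoprop-2-enoate | C=C(C)[C@@H](OCOC)[C@H](O[Si](OC(=O)C(Br)=C)(C(C)C)C(C)C)/C=C\C=C(C)\C[C@@H](OCOC)C=C | intermediate
19 | O8-[bromodi(propan-2-yl)silyl] ether of lactone 20 | C=C1C(=O)O[C@H](/C=C(\C)C[C@@H](OCOC)C=C)[C@H]1[C@@H](O[Si](Br)(C(C)C)C(C)C)[C@H](OCOC)C(C)=C | intermediate (not isolated)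
20 | (4R,5R)-4-[(1R,2R)-1-hydroxy-2-(methoxymethoxy)-3-methylbut-3-en-1-yl]-5-[(1E,4R)-4-(methoxymethoxy)-2-methylhexa-1,5-dien-1-yl]-3-methylideneoxolan-2-one | C=C1C(=O)O[C@H](/C=C(\C)C[C@@H](OCOC)C=C)[C@H]1[C@@H](O)[C@H](OCOC)C(C)=C | intermediate
21 | (2Z)-2-methylbut-2-enoic acid (angelic acid) | C/C=C(/C)C(=O)O | starting material
22 | (2Z)-2-methylbut-2-enoic 2,4,6-trichlorobenzoic anhydride | C/C=C(/C)C(=O)OC(=O)c1c(Cl)cc(Cl)cc1Cl | intermediate (not isolated)
23 | (1R,2R)-2-(methoxymethoxy)-1-{(2R,3S)-2-[(1E,4R)-4-(methoxymethoxy)-2-methylhexa-1,5-dien-1-yl]-4-methylidene-5-oxooxolan-3-yl}-3-methylbut-3-en-1-yl (2Z)-2-methylbut-2-enoate | C=C1C(=O)O[C@H](/C=C(\C)C[C@@H](OCOC)C=C)[C@H]1[C@@H](OC(=O)/C(C)=C\C)[C@H](OCOC)C(C)=C | intermediate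
24 | bis(bromomethyl) ether of diol 25 at O2 and O9 | C=C1C(=O)O[C@H](/C=C(\C)C[C@@H](OCBr)C=C)[C@H]1[C@@H](OC(=O)/C(C)=C\C)[C@H](OCBr)C(C)=C | intermediate (not isolated)
25 | (1R,2R)-2-hydroxy-1-{(2R,3S)-2-[(1E,4R)-4-hydroxy-2-methylhexa-1,5-dien-1-yl]-4-methylidene-5-oxooxolan-3-yl}-3-methylbut-3-en-1-yl (2Z)-2-methylbut-2-enoate | C=C1C(=O)O[C@H](/C=C(\C)C[C@@H](O)C=C)[C@H]1[C@@H](OC(=O)/C(C)=C\C)[C@H](O)C(C)=C | intermediate
26 | (3aS,4R,5R,6Z,8R,10E,11aR)-5,8-dihydroxy-6,10-dimethyl-3-methylidene-2-oxo-2,3,3a,4,5,8,9,11a-octahydrocyclodeca[b]furan-4-yl (2Z)-2-methylbut-2-enoate | C=C1C(=O)O[C@@H]2/C=C(\C)C[C@@H](O)/C=C(/C)[C@@H](O)[C@H](OC(=O)/C(C)=C\C)[C@@H]12 | target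

**Step count and risks**

Total steps: 13. Longest linear sequence: 12 (steps 1–5 and 7–13, from (S)-2-vinyloxirane); step 6 is a one-step branch.

Steps most likely to fail:

1. Step 10 (labelled Proposed new method). The silyl ester may be cleaved before carbopalladation, which would remove the tether and with it the facial control at C7. The allylpalladium may lose a β-hydride instead of being captured, or the carboxyl oxygen may be delivered through palladium (syn) and give the cis lactone. The fallback uses known chemistry and sets out from dienol 15. O8 is silylated (Et3SiCl, imidazole, CH2Cl2) to the triethylsilyl ether F1. F1 then undergoes the intermolecular Larock heteroannulation of the diene with 2-bromoprop-2-enoic acid 16 (Pd(OAc)2, Na2CO3, n-Bu4NCl, DMF, 60–80 °C), in which the vinylpalladium adds to the less hindered diene terminus C7 and the carboxylate closes on C6, to give the silyl-protected lactone F2. Facial selectivity is expected to be lower, so diastereomers would be separated at this stage. HF·pyridine then removes the silyl group and the route is rejoined at hydroxy lactone 20.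

2. Step 13. Cross metathesis between molecules may outrun ring closure and give oligomers, and ruthenium hydrides may isomerise the allylic alcohols to ketones. The fallback sets out from diol 25. O2 and O9 are bridged with iPr2SiCl2 (imidazole, CH2Cl2, high dilution) to give the cyclic di(propan-2-yl)silylene acetal F3. Metathesis of F3 then closes a seven-membered dioxasilepine, which can only hold a Z alkene, and the carbocycle with it, to give the silylene-bridged macrocycle F4. HF·pyridine removes the silicon bridge and gives target 26 directly.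

3. Step 7. Lithiation of the allyl ether may occur at the allylic methyl group instead of next to oxygen, which would give the wrong allylmetal, and the face selectivity of the borane may be eroded with the ynal. The fallback sets out from ynal 9 and replaces the allylboration by an auxiliary-controlled aldol. (S)-4-Benzyloxazolidin-2-one is acylated with (methoxymethoxy)acetic acid (pivaloyl chloride, Et3N; then the lithiated oxazolidinone) to give the glycolyl imide F5. Its boron enolate (Bu2BOTf, iPr2NEt, CH2Cl2, −78 °C) adds to 9 in an Evans syn aldol to give the syn-aldol adduct F6 with the 8,9-syn relation and the required absolute configuration. MeONHMe·HCl and AlMe3 convert F6 to the Weinreb amide F7, MeMgBr gives the methyl ketone F8, and methylenation with Cp2Ti(μ-Cl)(μ-CH2)AlMe2 rejoins the route at compound 14.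

**Further compounds**

F1 | step 10 | triethylsilyl ether of dienol 15 at O8 | C=C(C)[C@@H](OCOC)[C@H](O[Si](CC)(CC)CC)/C=C\C=C(C)\C[C@@H](OCOC)C=C
F2 | step 10 | O8-triethylsilyl ether of lactone 20 | C=C1C(=O)O[C@H](/C=C(\C)C[C@@H](OCOC)C=C)[C@H]1[C@@H](O[Si](CC)(CC)CC)[C@H](OCOC)C(C)=C
F3 | step 13 | cyclic di(propan-2-yl)silylene acetal of diol 25 bridging O2 and O9 (eleven-membered ring) | C=C1C(=O)O[C@H](/C=C(\C)C[C@@H](O[Si]2(C(C)C)C(C)C)C=C)[C@H]1[C@@H](OC(=O)/C(C)=C\C)[C@H](O2)C(C)=C
F4 | step 13 | target 26 with O2 and O9 bridged by di(propan-2-yl)silylene (seven-membered dioxasilepine on the ten-membered ring) | C=C1C(=O)O[C@@H]2/C=C(\C)C[C@@H](O[Si]3(C(C)C)C(C)C)/C=C(/C)[C@@H](O3)[C@H](OC(=O)/C(C)=C\C)[C@@H]12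
F5 | step 7 | (S)-4-benzyl-3-[(methoxymethoxy)acetyl]oxazolidin-2-one | COCOCC(=O)N1[C@@H](Cc2ccccc2)COC1=O
F6 | step 7 | (4S)-4-benzyl-3-[(2S,3R,6E,9R)-3-hydroxy-2,9-bis(methoxymethoxy)-7-methylundeca-6,10-dien-4-ynoyl]oxazolidin-2-one | C=C[C@H](OCOC)C/C(C)=C/C#C[C@@H](O)[C@H](OCOC)C(=O)N1[C@@H](Cc2ccccc2)COC1=O
F7 | step 7 | (2S,3R,6E,9R)-3-hydroxy-N-methoxy-2,9-bis(methoxymethoxy)-N,7-dimethylundeca-6,10-dien-4-ynamide | C=C[C@H](OCOC)C/C(C)=C/C#C[C@@H](O)[C@H](OCOC)C(=O)N(C)OC
F8 | step 7 | (3S,4R,7E,10R)-4-hydroxy-3,10-bis(methoxymethoxy)-8-methyldodeca-7,11-dien-5-yn-2-one | C=C[C@H](OCOC)C/C(C)=C/C#C[C@@H](O)[C@H](OCOC)C(C)=O
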